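## Structural features

The target is an acyclic wax ester. An unbranched, saturated C25 acyl chain (C1 carbonyl, C2–C24 methylenes, C25 methyl) is joined through the ester oxygen to a 2-phenylethyl group. The monosubstituted benzene ring of that group is the only ring, and two sp3 carbons separate it from the oxygen. There is no stereocentre and no C=C bond, so the molecule is achiral and no stereochemical relation has to be set. The only reactive group is the ester (hydrolysis, transesterification, hydride and organometallic reagents); the benzylic CH2 and the arene matter only under strongly oxidising conditions. The real difficulty is the chain: 25 is an odd number, whereas fats and ethene oligomers supply even numbers, and the 23 methylenes C2–C24 offer no handle, so a C–C bond made inside the chain normally leaves a function that must be erased afterwards. Homologues (C24 or C26 acyl) and methyl-branched isomers would be almost inseparable from the target, so chain length and linearity must come from the constitution of the precursors and the selectivity of the bond-forming step, not from purification. The key step exploits three features: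
- C1 is a single carbon at the oxidation level of carbon monoxide, placed between the chain and the oxygen.
- The segment C2–C25 has no branch, heteroatom or ring that could stop a metal hydride walking along it.
- This C24 segment is symmetric about the C13–C14 bond, so a double bond placed there lies equally far from two equivalent chain ends.

## Logic of the disconnections

Route in one sentence: 6 is made by isomerising three-component alkoxycarbonylation of the internal, symmetric alkene 2 with 3 and 4. This sentence does not fit the acylation of 4 by a ready-made C25 acid, which is the route drawn first.

**6 ⇒ 2 + 3 + 4 (by way of 5).**
- Bonds cut: C1–C2, the acyl C1–O bond and one C–H bond, all at once.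
- Reason: removing C1 changes the parity of the chain from odd to even and uncovers the symmetric C24 hydrocarbon 2. The ester linkage is made together with the chain end, so no separate acylation is needed. A chain-walking catalyst makes the position of the double bond irrelevant, so the most easily made positional isomer can serve as precursor.
- Gain: a C33 ester falls apart into a gas (3), a bulk alcohol (4) and a symmetric hydrocarbon (2). No atom is lost and no redox adjustment or protecting group is needed.
- Demand on the forward step: the catalyst must move the double bond of 2 over eleven positions to the stage of 5 and must carbonylate only the terminal carbon. Cleavage of the metal acyl by 4 must also outrun catalyst decay.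
- Stopping at 5 as a purchased precursor is rejected. It would hand the chain-building problem to a supplier exactly as the purchase of the C25 acid does, and the key step does not need the terminal isomer.

**2 ⇒ 1 + 1.**
- Bond cut: C12=C13 of 2, which becomes C13–C14 of 6.
- Reason: the cut lies on the symmetry element, so the forward reaction is a homodimerisation with no cross-selectivity problem. The double bond it leaves is not erased afterwards but serves as the handle for the key step.
- Gain: a waxy C24 alkene is reduced to one distillable C13 liquid.
- Demand: the coupling must run without double-bond migration, because migration followed by further exchange would scramble the chain length. The two terminal CH2 groups must leave as a gas to drive the equilibrium. The E/Z geometry of 2 is of no consequence.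

1, 3 and 4 are purchased.

## Other disconnections considered

**Alternative 1:** cut of the acyl C1–O bond only, the first idea that comes to mind.
- Forward key step: esterification of pentacosanoic acid A1 with 4 under acid catalysis or carbodiimide activation.
- Ground for preferring the chosen plan: this is a single safe step, but it leaves the real difficulty untouched, because the odd C25 chain is simply bought. If A1 has to be made, the natural precursor is the even-chain tetracosanoic acid A2. That route needs a one-carbon homologation of the Arndt–Eistert type (three operations and a diazoalkane) and is longer than the chosen plan. The chosen plan installs the same extra carbon from 3 in the step that also makes the ester.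

**Alternative 2:** cut of C8–C9.
- Forward key step: mixed Kolbe electrolysis, an anodic decarboxylative radical–radical coupling of octadecanoic acid A5 (C9–C25) with the half ester 9-oxo-9-(2-phenylethoxy)nonanoic acid A4 (C1–C8). A4 is made from nonanedioic acid A3 and 4.
- Merits: the step count is the same and the coupling is traceless.
- Grounds for preferring the chosen plan:
  - Two free radicals of like reactivity combine statistically, so both symmetric dimers must form alongside 6.
  - The mono-esterification of symmetric A3 is statistical too.
  - The anode potential of a Kolbe reaction lies near the potential at which the alkylbenzene ring of A4 begins to be oxidised.
  - The methanolic, partly neutralised electrolyte turns basic towards the end and invites transesterification.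
  - Two carbons are lost as carbon dioxide.
  - The chosen plan has no statistical step and no oxidant.

**Alternative 3:** cut of C10–C11.
- Forward key step: olefin cross-metathesis of 2-phenylethyl undec-10-enoate A6 (an ester of 4) with hexadec-1-ene A7 to give 2-phenylethyl (E)-pentacos-10-enoate A8, followed by hydrogenation.
- Grounds for preferring the chosen plan: both partners are unhindered terminal alkenes of the same reactivity class, so the product distribution is statistical. The route needs three steps, and the double bond of A8 is made only to be destroyed. The chosen plan uses the same reaction type as a homodimerisation, where statistics play no part, and turns the resulting double bond into the ester instead of reducing it.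

Key step: step 2

Assumption: the target SMILES holds no stereocentre and no stereogenic double bond. The compound is achiral, so the demand for a single enantiomer is met by any constitutionally correct synthesis.

## Steps

Step 1
Reactants: 1 tridec-1-ene (two molecules)
Product: 2 tetracos-12-ene, drawn as the expected major E isomer (the minor Z isomer is not separated)
Conditions: (H2IMes)(PCy3)Cl2Ru=CHPh (0.2 mol %), 1,4-benzoquinone (2 mol %), neat, 45 °C, 50 mbar; SiO2 plug (hexane); unreacted 1 distilled off; crystallisation from cold acetone
Reagents that add atoms: none
Why: Olefin self-metathesis of an unhindered terminal alkene through ruthenacyclobutanes; loss of the gaseous C2 fragment under reduced pressure drives the equilibrium to 2, and identical partners exclude any cross-selectivity problem. Benzoquinone intercepts ruthenium hydrides and should suppress double-bond migration, which keeps the chain at exactly C24; no stereocentre is formed and the E/Z geometry is erased in step 2.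

Step 2
Reactants: 2 tetracos-12-ene; 3 carbon monoxide; 4 2-phenylethanol
Product: 6 2-phenylethyl pentacosanoate, via tetracos-1-ene 5 (not isolated)
Conditions: Pd(OAc)2 (1 mol %), dtbpx (4 mol %), MeSO3H (8 mol %), 3 (20 bar), 4 (8 equiv), toluene, 90 °C; dtbpx = 1,2-bis(di-tert-butylphosphinomethyl)benzene
Reagents that add atoms: none
Why: Isomerising alkoxycarbonylation (hydroesterification) through the palladium hydride cycle, the reaction type known for turning internal linear alkenes and mid-chain unsaturated fatty esters into terminal linear esters. The cationic hydride [(dtbpx)Pd–H]+, formed from the catalyst precursors and 4, adds to C12=C13 of 2 and travels along the chain by fast, reversible β-hydride elimination and reinsertion, so that all positional isomers up to 5 and all palladium alkyls equilibrate. Insertion of 3 is also reversible, and the slow, irreversible step is the attack of 4 on the palladium acyl. The four tert-butyl groups of the rigid, wide-bite-angle diphosphine crowd the acyl site so much that alcoholysis of every α-branched acyl should cost far more than that of the n-alkyl acyl, so under these Curtin–Hammett conditions the whole isomer pool drains through the terminal alkyl, and C1–C2, C1–O and one C–H bond of 6 form in one operation in which every atom of 2, 3 and 4 is kept. The selectivity needed is purely regiochemical (the chain end against eleven distinct internal positions), and the substrate secures it in three ways: C2–C25 holds no branch, heteroatom or ring that could stop or trap the walking hydride, the two ends of 2 are equivalent by symmetry so that both walking directions give 6, and the only C=C bond is consumed so that no second carbonylation can follow. No ring is closed and no stereocentre is created, and the E/Z geometry of 2 is erased. The new ester, the phenyl ring and the excess primary alcohol should tolerate the weakly acidic, non-oxidising medium; excess 4 is distilled off and 6 is crystallised from acetone, which should leave traces of branched isomers in the mother liquor.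

## Compound list

1 | tridec-1-ene | CCCCCCCCCCCC=C | starting material
2 | tetracos-12-ene (major E isomer drawn) | CCCCCCCCCCC/C=C/CCCCCCCCCCC | intermediate
3 | carbon monoxide | [C-]#[O+] | starting material
4 | 2-phenylethanol | OCCc1ccccc1 | starting material
5 | tetracos-1-ene (not isolated) | CCCCCCCCCCCCCCCCCCCCCCC=C | intermediate
6 | 2-phenylethyl pentacosanoate | CCCCCCCCCCCCCCCCCCCCCCCCC(=O)OCCc1ccccc1 | target

## Step count and risk

Total step count: 2. Longest linear sequence: 2. The route has only two steps, so the list of uncertain steps is complete with the key step and step 1.

**Step 2 (key step).** Two processes are most likely to go wrong.
- Slow turnover. The stationary share of the terminal palladium alkyl falls as the number of internal positions grows (twelve distinct positions in a C24 chain). In addition, 4 diluted in toluene should cleave the acyl more slowly than a small alcohol used as solvent. Decay of the hydride to palladium black may therefore overtake carbonylation.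
- Premature trapping of an internal acyl next to the chain end. This would erode linearity, and crystallisation may not fully repair it.

The fallback gives up chain walking and carbonylation and joins the chain at C12–C13 by known alkyl–alkyl cross-coupling. It sets out from 1 and 4 and comes back to the route at 6. Compound 4 is esterified with purchased 12-bromododecanoic acid F1 (cat. TsOH, toluene, water separator) to give 2-phenylethyl 12-bromododecanoate F2. Compound 1 is hydroborated with 9-BBN-H (THF, rt, anti-Markovnikov) to give B-tridecyl-9-borabicyclo[3.3.1]nonane F3. F3 is coupled in the same flask with F2 under alkyl–alkyl Suzuki–Miyaura conditions (Pd(OAc)2, PCy3, K3PO4·H2O, THF, rt), which an ester tolerates. Here C13 + C12 fix the chain length by constitution.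

**Step 1.** The most likely failure is double-bond migration caused by ruthenium hydride decomposition species while metathesis is still running. Migrated alkenes re-enter the exchange, chain-length fidelity is lost, and the error would be carried into the ester, where it cannot be removed. A second failure is incomplete conversion, if the gaseous by-product is retained in the thickening melt.

The fallback replaces the reversible alkylidene exchange by an irreversible reductive carbonyl coupling. It sets out from 1 and comes back to the route at 2. Compound 1 is ozonised (O3, CH2Cl2, −78 °C, then Me2S) to give dodecanal F4, which can also be bought. F4 is dimerised by McMurry coupling (TiCl4, Zn, THF, reflux) to give 2 as an E/Z mixture. The chain length follows from C12 + C12, and no exchange process operates that could alter the chain length.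

## Further compounds

F1 | step 2 | 12-bromododecanoic acid | OC(=O)CCCCCCCCCCCBr
F2 | step 2 | 2-phenylethyl 12-bromododecanoate | BrCCCCCCCCCCCC(=O)OCCc1ccccc1
F3 | step 2 | B-tridecyl-9-borabicyclo[3.3.1]nonane | CCCCCCCCCCCCCB1C2CCCC1CCC2
F4 | step 1 | dodecanal | CCCCCCCCCCCC=O
A1 | alternative 1 | pentacosanoic acid | CCCCCCCCCCCCCCCCCCCCCCCCC(=O)O
A2 | alternative 1 | tetracosanoic acid | CCCCCCCCCCCCCCCCCCCCCCCC(=O)O
A3 | alternative 2 | nonanedioic acid | OC(=O)CCCCCCCC(=O)O
A4 | alternative 2 | 9-oxo-9-(2-phenylethoxy)nonanoic acid | OC(=O)CCCCCCCC(=O)OCCc1ccccc1
A5 | alternative 2 | octadecanoic acid | CCCCCCCCCCCCCCCCCC(=O)O
A6 | alternative 3 | 2-phenylethyl undec-10-enoate | C=CCCCCCCCCC(=O)OCCc1ccccc1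
A7 | alternative 3 | hexadec-1-ene | CCCCCCCCCCCCCCC=C
A8 | alternative 3 | 2-phenylethyl (E)-pentacos-10-enoate | CCCCCCCCCCCCCC/C=C/CCCCCCCCC(=O)OCCc1ccccc1
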